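**Retrosynthetic overview**
1. The last step is a global acid methanolysis of two MOM ethers and one TBS ether on the fully assembled chalcone.
2. The enone C=C comes from a Claisen–Schmidt condensation of a ring A acetophenone (2-OH free, 4-OMOM, 3-prenyl) with a ring B benzaldehyde (4-OMOM, silyl-protected side chain at C3).
3. Ring A ketone: 2,4-dihydroxyacetophenone, then 4-O-(1,1-dimethylpropargyl) ether, Lindlar semihydrogenation, aromatic Claisen rearrangement (prenyl to C3) and 4-O-MOM.
4. Ring B aldehyde: methyl 2-(2-hydroxyphenyl)acetate, then para-bromination, MOM, Weinreb amide and isopropenyl Grignard give an isopropenyl ketone. A ketoreductase-catalysed asymmetric reduction sets the only stereocentre (R), followed by TBS protection and Li–Br exchange/DMF.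
5. No ring is formed: both benzene rings come intact from the starting materials (ring A fragment first, ring B fragment second, then joined).

Assumption: a ketoreductase with the required Si-face selectivity for the isopropenyl ketone is found in a standard enzyme screening panel; this has not been verified for this exact substrate.

**Step 1**
Reactants: 1 1-(2,4-dihydroxyphenyl)ethan-1-one; 2 3-chloro-3-methylbut-1-yne
Product: 3 1-{2-hydroxy-4-[(2-methylbut-3-yn-2-yl)oxy]phenyl}ethan-1-one
Conditions: K2CO3, KI (cat.), CuI (cat.), acetone, 56 °C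
Reagents that add atoms: none
Why: Copper-assisted propargylic O-alkylation (Williamson-type) occurs only at the 4-OH, because the 2-OH is tied up in a hydrogen bond to the ketone and is much less nucleophilic.

**Step 2**
Reactants: 3 1-{2-hydroxy-4-[(2-methylbut-3-yn-2-yl)oxy]phenyl}ethan-1-one
Product: 4 1-{2-hydroxy-4-[(2-methylbut-3-en-2-yl)oxy]phenyl}ethan-1-one
Conditions: H2 (1 atm), Pd/CaCO3 poisoned with Pb(OAc)2 (Lindlar catalyst), quinoline, EtOAc, rt
Reagents that add atoms: none
Why: Lindlar semihydrogenation stops at the terminal alkene and leaves the aryl ketone and aryl ether untouched.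

**Step 3**
Reactants: 4 1-{2-hydroxy-4-[(2-methylbut-3-en-2-yl)oxy]phenyl}ethan-1-one
Product: 6 1-[2,4-dihydroxy-3-(3-methylbut-2-en-1-yl)phenyl]ethan-1-one, via ortho-dienone 5 (not isolated)
Conditions: N,N-diethylaniline, 140 °C
Reagents that add atoms: none
Why: Aromatic Claisen ([3,3]-sigmatropic) rearrangement of the 1,1-dimethylallyl ether delivers a linear prenyl group to C3, the ortho position favoured by bond fixation in the chelated 2-hydroxyaryl ketone, and the dienone tautomerises to the phenol.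

**Step 4**
Reactants: 6 1-[2,4-dihydroxy-3-(3-methylbut-2-en-1-yl)phenyl]ethan-1-one
Product: 7 1-[2-hydroxy-4-(methoxymethoxy)-3-(3-methylbut-2-en-1-yl)phenyl]ethan-1-one
Conditions: MOMCl, K2CO3, acetone, 0 °C to rt
Reagents that add atoms: chloromethyl methyl ether, COCCl
Why: MOM protection (O-alkylation) takes place selectively at the non-chelated 4-OH under mild carbonate conditions.

**Step 5**
Reactants: 8 methyl 2-(2-hydroxyphenyl)acetate
Product: 9 methyl 2-(5-bromo-2-hydroxyphenyl)acetate
Conditions: NBS (1.0 equiv), MeCN, 0 °C to rt, dark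
Reagents that add atoms: N-bromosuccinimide, O=C1CCC(=O)N1Br
Why: Electrophilic aromatic bromination with NBS in acetonitrile is para-selective for phenols, which places the bromine at C5, the future formyl position.

**Step 6**
Reactants: 9 methyl 2-(5-bromo-2-hydroxyphenyl)acetate
Product: 10 methyl 2-[5-bromo-2-(methoxymethoxy)phenyl]acetate
Conditions: MOMCl, i-Pr2NEt, CH2Cl2, 0 °C to rt
Reagents that add atoms: chloromethyl methyl ether, COCCl
Why: MOM protection of the phenol gives an ether that tolerates the organomagnesium, organolithium and hydroxide steps ahead.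

**Step 7**
Reactants: 10 methyl 2-[5-bromo-2-(methoxymethoxy)phenyl]acetate
Product: 11 2-[5-bromo-2-(methoxymethoxy)phenyl]-N-methoxy-N-methylacetamide
Conditions: MeNHOMe·HCl, i-PrMgCl, THF, −20 to 0 °C; then aq. NH4Cl
Reagents that add atoms: N,O-dimethylhydroxylamine hydrochloride, CNOC.Cl
Why: Aminolysis of the ester by the magnesium amide formed in the flask (Weinreb amide synthesis) is fast at low temperature, where the aryl bromide does not undergo halogen–magnesium exchange.

**Step 8**
Reactants: 11 2-[5-bromo-2-(methoxymethoxy)phenyl]-N-methoxy-N-methylacetamide; 12 isopropenylmagnesium bromide (prop-1-en-2-ylmagnesium bromide, THF solution)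
Product: 14 1-[5-bromo-2-(methoxymethoxy)phenyl]-3-methylbut-3-en-2-one, via magnesium chelate 13 (not isolated)
Conditions: THF, −20 to 0 °C; then cold aq. NH4Cl
Reagents that add atoms: none
Why: Weinreb ketone synthesis: the stable five-membered magnesium chelate prevents over-addition and releases the isopropenyl ketone only on cold aqueous quench.

**Step 9**
Reactants: 14 1-[5-bromo-2-(methoxymethoxy)phenyl]-3-methylbut-3-en-2-one
Product: 15 (2R)-1-[5-bromo-2-(methoxymethoxy)phenyl]-3-methylbut-3-en-2-ol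
Conditions: ketoreductase ((R)-selective, NADPH-dependent), NADP+ (cat.), i-PrOH, KH2PO4/K2HPO4 buffer pH 7.0, DMSO (5% v/v), 30 °C
Reagents that add atoms: none
Why: Biocatalytic asymmetric carbonyl reduction: the ketoreductase (an NADPH-dependent alcohol dehydrogenase of the oxidoreductase class) delivers hydride to the Si face of the prochiral ketone and so sets the only stereocentre as (R), while the C=C, aryl bromide and MOM ether are inert and isopropanol recycles the cofactor.

**Step 10**
Reactants: 15 (2R)-1-[5-bromo-2-(methoxymethoxy)phenyl]-3-methylbut-3-en-2-ol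
Product: 16 {[(2R)-1-[5-bromo-2-(methoxymethoxy)phenyl]-3-methylbut-3-en-2-yl]oxy}(tert-butyl)dimethylsilane
Conditions: TBSCl, imidazole, DMF, rt
Reagents that add atoms: tert-butyldimethylsilyl chloride, CC(C)(C)[Si](C)(C)Cl
Why: Silylation of the secondary allylic alcohol masks the acidic OH for the organolithium step without touching the C–O stereocentre.

**Step 11**
Reactants: 16 {[(2R)-1-[5-bromo-2-(methoxymethoxy)phenyl]-3-methylbut-3-en-2-yl]oxy}(tert-butyl)dimethylsilane
Product: 19 3-[(2R)-2-{[tert-butyl(dimethyl)silyl]oxy}-3-methylbut-3-en-1-yl]-4-(methoxymethoxy)benzaldehyde, via aryllithium 17 (not isolated), via lithium hemiaminolate 18 (not isolated)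
Conditions: n-BuLi, THF, −78 °C; DMF, −78 to 0 °C; then aq. NH4Cl
Reagents that add atoms: N,N-dimethylformamide, CN(C)C=O
Why: Lithium–bromine exchange is faster than any deprotonation at −78 °C, and formylation of the aryllithium with DMF (Bouveault reaction) gives the aldehyde on hydrolysis of the hemiaminolate.

**Step 12**
Reactants: 7 1-[2-hydroxy-4-(methoxymethoxy)-3-(3-methylbut-2-en-1-yl)phenyl]ethan-1-one; 19 3-[(2R)-2-{[tert-butyl(dimethyl)silyl]oxy}-3-methylbut-3-en-1-yl]-4-(methoxymethoxy)benzaldehyde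
Product: 21 (2E)-3-{3-[(2R)-2-{[tert-butyl(dimethyl)silyl]oxy}-3-methylbut-3-en-1-yl]-4-(methoxymethoxy)phenyl}-1-[2-hydroxy-4-(methoxymethoxy)-3-(3-methylbut-2-en-1-yl)phenyl]prop-2-en-1-one, via aldol adduct 20 (not isolated)
Conditions: KOH (50% aq.), EtOH, 0 °C to rt; neutralise to pH 6
Reagents that add atoms: none
Why: Claisen–Schmidt condensation (aldol addition, then E1cB dehydration) of the methyl ketone with the non-enolisable aldehyde gives the thermodynamically favoured (E)-enone, and MOM and TBS ethers and both alkenes are stable to hydroxide.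

**Step 13**
Reactants: 21 (2E)-3-{3-[(2R)-2-{[tert-butyl(dimethyl)silyl]oxy}-3-methylbut-3-en-1-yl]-4-(methoxymethoxy)phenyl}-1-[2-hydroxy-4-(methoxymethoxy)-3-(3-methylbut-2-en-1-yl)phenyl]prop-2-en-1-one
Product: 22 (2E)-1-[2,4-dihydroxy-3-(3-methylbut-2-en-1-yl)phenyl]-3-{4-hydroxy-3-[(2R)-2-hydroxy-3-methylbut-3-en-1-yl]phenyl}prop-2-en-1-one
Conditions: HCl (1.25 M in MeOH), MeOH/THF, 0 °C to rt, stopped at full conversion
Reagents that add atoms: none
Why: Acid-catalysed acetal methanolysis removes both MOM groups and solvolyses the silyl ether under dilute, cold conditions that do not break the C–O bond at the stereocentre.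

**Compound list**
1 | 1-(2,4-dihydroxyphenyl)ethan-1-one (2,4-dihydroxyacetophenone) | CC(=O)c1ccc(O)cc1O | starting material
2 | 3-chloro-3-methylbut-1-yne | CC(C)(Cl)C#C | starting material
3 | 1-{2-hydroxy-4-[(2-methylbut-3-yn-2-yl)oxy]phenyl}ethan-1-one | CC(=O)c1ccc(OC(C)(C)C#C)cc1O | intermediate
4 | 1-{2-hydroxy-4-[(2-methylbut-3-en-2-yl)oxy]phenyl}ethan-1-one | CC(=O)c1ccc(OC(C)(C)C=C)cc1O | intermediate
5 | 4-acetyl-3-hydroxy-2-(3-methylbut-2-en-1-yl)cyclohexa-3,5-dien-1-one (ortho-dienone, racemic at C2, formed in the flask) | CC(=O)C1=C(O)C(CC=C(C)C)C(=O)C=C1 | intermediate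
6 | 1-[2,4-dihydroxy-3-(3-methylbut-2-en-1-yl)phenyl]ethan-1-one | CC(=O)c1ccc(O)c(CC=C(C)C)c1O | intermediate
7 | 1-[2-hydroxy-4-(methoxymethoxy)-3-(3-methylbut-2-en-1-yl)phenyl]ethan-1-one | CC(=O)c1ccc(OCOC)c(CC=C(C)C)c1O | intermediate
8 | methyl 2-(2-hydroxyphenyl)acetate | COC(=O)Cc1ccccc1O | starting material
9 | methyl 2-(5-bromo-2-hydroxyphenyl)acetate | COC(=O)Cc1cc(Br)ccc1O | intermediate
10 | methyl 2-[5-bromo-2-(methoxymethoxy)phenyl]acetate | COC(=O)Cc1cc(Br)ccc1OCOC | intermediate
11 | 2-[5-bromo-2-(methoxymethoxy)phenyl]-N-methoxy-N-methylacetamide | CON(C)C(=O)Cc1cc(Br)ccc1OCOC | intermediate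
12 | isopropenylmagnesium bromide (prop-1-en-2-ylmagnesium bromide) | C=C(C)[Mg]Br | starting material
13 | bromomagnesium 1-[5-bromo-2-(methoxymethoxy)phenyl]-2-[methoxy(methyl)amino]-3-methylbut-3-en-2-olate (tetrahedral chelate, racemic at the new centre, formed in the flask) | C=C(C)C(Cc1cc(Br)ccc1OCOC)(O[Mg]Br)N(C)OC | intermediate
14 | 1-[5-bromo-2-(methoxymethoxy)phenyl]-3-methylbut-3-en-2-one | C=C(C)C(=O)Cc1cc(Br)ccc1OCOC | intermediate
15 | (2R)-1-[5-bromo-2-(methoxymethoxy)phenyl]-3-methylbut-3-en-2-ol | C=C(C)[C@H](O)Cc1cc(Br)ccc1OCOC | intermediate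
16 | {[(2R)-1-[5-bromo-2-(methoxymethoxy)phenyl]-3-methylbut-3-en-2-yl]oxy}(tert-butyl)dimethylsilane | C=C(C)[C@H](O[Si](C)(C)C(C)(C)C)Cc1cc(Br)ccc1OCOC | intermediate
17 | {3-[(2R)-2-{[tert-butyl(dimethyl)silyl]oxy}-3-methylbut-3-en-1-yl]-4-(methoxymethoxy)phenyl}lithium (formed in the flask) | C=C(C)[C@H](O[Si](C)(C)C(C)(C)C)Cc1cc([Li])ccc1OCOC | intermediate
18 | lithium (dimethylamino){3-[(2R)-2-{[tert-butyl(dimethyl)silyl]oxy}-3-methylbut-3-en-1-yl]-4-(methoxymethoxy)phenyl}methanolate (both epimers at the hemiaminal carbon, formed in the flask) | C=C(C)[C@H](O[Si](C)(C)C(C)(C)C)Cc1cc(C(O[Li])N(C)C)ccc1OCOC | intermediate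
19 | 3-[(2R)-2-{[tert-butyl(dimethyl)silyl]oxy}-3-methylbut-3-en-1-yl]-4-(methoxymethoxy)benzaldehyde | C=C(C)[C@H](O[Si](C)(C)C(C)(C)C)Cc1cc(C=O)ccc1OCOC | intermediate
20 | 3-{3-[(2R)-2-{[tert-butyl(dimethyl)silyl]oxy}-3-methylbut-3-en-1-yl]-4-(methoxymethoxy)phenyl}-3-hydroxy-1-[2-hydroxy-4-(methoxymethoxy)-3-(3-methylbut-2-en-1-yl)phenyl]propan-1-one (both epimers at the new carbinol, formed in the flask) | C=C(C)[C@H](O[Si](C)(C)C(C)(C)C)Cc1cc(C(O)CC(=O)c2ccc(OCOC)c(CC=C(C)C)c2O)ccc1OCOC | intermediate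
21 | (2E)-3-{3-[(2R)-2-{[tert-butyl(dimethyl)silyl]oxy}-3-methylbut-3-en-1-yl]-4-(methoxymethoxy)phenyl}-1-[2-hydroxy-4-(methoxymethoxy)-3-(3-methylbut-2-en-1-yl)phenyl]prop-2-en-1-one | C=C(C)[C@H](O[Si](C)(C)C(C)(C)C)Cc1cc(/C=C/C(=O)c2ccc(OCOC)c(CC=C(C)C)c2O)ccc1OCOC | intermediate
22 | (2E)-1-[2,4-dihydroxy-3-(3-methylbut-2-en-1-yl)phenyl]-3-{4-hydroxy-3-[(2R)-2-hydroxy-3-methylbut-3-en-1-yl]phenyl}prop-2-en-1-one | C=C(C)[C@H](O)Cc1cc(/C=C/C(=O)c2ccc(O)c(CC=C(C)C)c2O)ccc1O | target

**Totals**
Total step count: 13 (ring A fragment 4 steps, ring B fragment 7 steps, 2 joint steps).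
Longest linear sequence: 9 steps (8 to 22, steps 5 to 13).

**Three steps most likely to fail**

Step 9 (enzymatic reduction). The ketone is flanked by two bulky groups, so a panel may give no enzyme with both high activity and high (R)-selectivity. Fallback: set out from 14 and reduce it 1,2-selectively (NaBH4, CeCl3·7H2O, MeOH, −40 °C) to racemic 1-[5-bromo-2-(methoxymethoxy)phenyl]-3-methylbut-3-en-2-ol F3. Then run a Sharpless kinetic resolution (Ti(OiPr)4 10 mol%, L-(+)-diisopropyl tartrate 12 mol%, t-BuOOH 0.6 equiv, 4 Å molecular sieves, CH2Cl2, −20 °C). The (S)-enantiomer is epoxidised faster to the erythro epoxy alcohol (1S)-2-[5-bromo-2-(methoxymethoxy)phenyl]-1-[(2R)-2-methyloxiran-2-yl]ethan-1-ol F4, which is removed by chromatography. The slow-reacting (R)-alcohol is recovered (at most 50%) and the route is rejoined at 15.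

Step 3 (Claisen rearrangement). Some migration to C5, loss of isoprene from the tertiary allyl ether, or cyclisation of the ortho-prenyl phenol to a chroman can lower the yield. Fallback: set out from 1 and iodinate between the two hydroxyls (I2, HIO3, aq. EtOH, rt) to give 1-(2,4-dihydroxy-3-iodophenyl)ethan-1-one F1. Protect the 4-OH (MOMCl, K2CO3, acetone) to give 1-[2-hydroxy-3-iodo-4-(methoxymethoxy)phenyl]ethan-1-one F2. A Stille coupling with tributyl(3-methylbut-2-en-1-yl)stannane (Pd(PPh3)4, DMF, 90 °C) then installs the linear prenyl group at the carbon that carried iodine, and the route is rejoined at 7.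

Step 13 (global deprotection). Acid can cyclise the ortho-prenyl resorcinol unit to a chroman, close the 2'-hydroxychalcone to a flavanone, or ionise the allylic alcohol. Fallback: set out from 19 and remove MOM and TBS at this simpler stage, where neither the prenylated resorcinol nor the chalcone is present (HCl in MeOH, 0 °C to rt). This gives 4-hydroxy-3-[(2R)-2-hydroxy-3-methylbut-3-en-1-yl]benzaldehyde F5. Condense F5 without protecting groups with the free diphenol ketone 6 (60% aq. KOH, EtOH, rt, 48 to 72 h, then careful neutralisation). The yield will be lower, but no acid touches the finished chalcone, and the route is rejoined directly at 22.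

**Further compounds**
F1 | step 3 | 1-(2,4-dihydroxy-3-iodophenyl)ethan-1-one | CC(=O)c1ccc(O)c(I)c1O
F2 | step 3 | 1-[2-hydroxy-3-iodo-4-(methoxymethoxy)phenyl]ethan-1-one | CC(=O)c1ccc(OCOC)c(I)c1O
F3 | step 9 | racemic 1-[5-bromo-2-(methoxymethoxy)phenyl]-3-methylbut-3-en-2-ol | C=C(C)C(O)Cc1cc(Br)ccc1OCOC
F4 | step 9 | (1S)-2-[5-bromo-2-(methoxymethoxy)phenyl]-1-[(2R)-2-methyloxiran-2-yl]ethan-1-ol | C[C@@]1(CO1)[C@@H](O)Cc1cc(Br)ccc1OCOC
F5 | step 13 | 4-hydroxy-3-[(2R)-2-hydroxy-3-methylbut-3-en-1-yl]benzaldehyde | C=C(C)[C@H](O)Cc1cc(C=O)ccc1O
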